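The route rests on the dihydropyran ring of the chroman unit: its O1–C2(CH3)2–C3H2 segment is read as isobutylene oxide, to be stitched between benzylic carbon C4 and aryl carbon C8a. In one flask the methyl group of 2,6-difluorotoluene is metalated and opens the epoxide (C4–C3 bond); the released tertiary alkoxide then displaces one ortho fluorine (O1–C8a bond), a formal [3+3] annulation to 5-fluoro-2,2-dimethylchroman. Acylation para to O1 then puts a keto ester at C6, which activates the surviving C5 fluorine for exchange by methoxide. The derived arylacetic acid and 2,4-dihydroxy-6-methoxybenzaldehyde close the coumarin by a Perkin condensation.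

Key step: step 1

Remark: chroman numbering (O1, C2, C3, C4, C4a, C5 to C8, C8a) is used for the bicyclic aryl unit; the target has no stereocentre and the aryl–coumarin bond is assumed to rotate freely, so no step needs stereocontrol.

Step 1
Reactants: 1 2,6-difluorotoluene; 2 2,2-dimethyloxirane (isobutylene oxide)
Product: 5 5-fluoro-2,2-dimethylchroman, via benzylic potassium species 3 (not isolated), via tertiary potassium alkoxide 4 (not isolated)
Conditions: LiN(iPr)2, KOtBu, THF, −78 °C; then 2, −78 → 0 °C; then DMPU, 65 °C
Reagents that add atoms: none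
Why: The mixed lithium/potassium amide base removes a proton from the methyl group of 1 (lateral metalation; the two flanking fluorines acidify it and the amide base lets any ring anion equilibrate to the benzylic one), and benzylic species 3 opens epoxide 2 by SN2 attack at its unsubstituted CH2, forming the C4–C3 bond and tertiary alkoxide 4. On warming with DMPU, 4 adds to the fluorine-bearing ring carbon and fluoride leaves (intramolecular SNAr), forming the O1–C8a bond. The closest known reaction types are the benzylic metalation–epoxide alkylation of fluorotoluenes and the SNAr cyclisation of 3-(2-fluorophenyl)propanols to chromans, here run consecutively in one flask as a formal [3+3] annulation. The dihydropyran ring closes in 6-exo-trig mode by ipso addition–elimination, helped by the gem-dimethyl group and by the inductive pull of the second fluorine. No stereocentre is formed. The step needs benzylic rather than ring deprotonation (amide superbase, doubly fluorine-flanked methyl), attack at the CH2 rather than the quaternary epoxide carbon (sterics), and no choice between the fluorines (they are equivalent by symmetry, and the one that stays becomes the later C5 handle).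

Step 2
Reactants: 5 5-fluoro-2,2-dimethylchroman; 6 methyl chlorooxoacetate
Product: 7 methyl 2-(5-fluoro-2,2-dimethylchroman-6-yl)-2-oxoacetate
Conditions: AlCl3, CH2Cl2, −20 → 0 °C
Reagents that add atoms: none
Why: Friedel–Crafts acylation: the ring oxygen O1 directs the acylium ion to its para position C6, which is also ortho to the small fluorine (the pattern known from acylation of 3-fluoroanisole), and no Lewis-acid-labile methyl ether is present yet.

Step 3
Reactants: 7 methyl 2-(5-fluoro-2,2-dimethylchroman-6-yl)-2-oxoacetate
Product: 8 methyl 2-(5-methoxy-2,2-dimethylchroman-6-yl)-2-oxoacetate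
Conditions: NaOMe, MeOH, 60 °C
Reagents that add atoms: sodium methoxide, C[O-].[Na+]
Why: Nucleophilic aromatic substitution (SNAr): the ortho keto ester stabilises the Meisenheimer adduct so that methoxide replaces the C5 fluoride, and methanol as solvent keeps the ester as the methyl ester.

Step 4
Reactants: 8 methyl 2-(5-methoxy-2,2-dimethylchroman-6-yl)-2-oxoacetate
Product: 10 2-(5-methoxy-2,2-dimethylchroman-6-yl)acetic acid, via hydrazone carboxylate 9 (not isolated)
Conditions: N2H4·H2O, KOH, diethylene glycol, 120 °C then 190 °C; aq. HCl
Reagents that add atoms: potassium hydroxide, [K+].[OH-]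
Why: Wolff–Kishner reduction in the Huang-Minlon form: saponification, hydrazone formation to 9 and base-induced loss of N2 turn the keto group into CH2, the standard passage from an arylglyoxylate to an arylacetic acid, under which both aryl ethers are inert.

Step 5
Reactants: 10 2-(5-methoxy-2,2-dimethylchroman-6-yl)acetic acid; 11 2,4-dihydroxy-6-methoxybenzaldehyde
Product: 13 7-hydroxy-5-methoxy-3-(5-methoxy-2,2-dimethylchroman-6-yl)-2H-chromen-2-one (target), via 7-acetoxycoumarin 12 (not isolated)
Conditions: Ac2O, Et3N, 120 °C; then MeOH, 60 °C; aq. HCl
Reagents that add atoms: none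
Why: Perkin (Perkin–Oglialoro) coumarin synthesis: the mixed anhydride of 10 condenses with the aldehyde of acetylated 11 and the ortho oxygen lactonises to 7-acetate 12, whose activated aryl acetate is then cleaved by Et3N-mediated methanolysis to free the 7-hydroxyl.

Compound list
1 | 2,6-difluorotoluene | Cc1c(F)cccc1F | starting material
2 | 2,2-dimethyloxirane (isobutylene oxide) | CC1(C)CO1 | starting material
3 | 2,6-difluorobenzylpotassium (formed in the flask) | [K+].[CH2-]c1c(F)cccc1F | intermediate
4 | potassium 4-(2,6-difluorophenyl)-2-methylbutan-2-olate (formed in the flask) | [K+].CC(C)([O-])CCc1c(F)cccc1F | intermediate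
5 | 5-fluoro-2,2-dimethylchroman (5-fluoro-2,2-dimethyl-3,4-dihydro-2H-chromene) | CC1(C)CCc2c(F)cccc2O1 | intermediate
6 | methyl chlorooxoacetate (methyl oxalyl chloride) | COC(=O)C(=O)Cl | starting material
7 | methyl 2-(5-fluoro-2,2-dimethylchroman-6-yl)-2-oxoacetate | COC(=O)C(=O)c1ccc2c(c1F)CCC(C)(C)O2 | intermediate
8 | methyl 2-(5-methoxy-2,2-dimethylchroman-6-yl)-2-oxoacetate | COC(=O)C(=O)c1ccc2c(c1OC)CCC(C)(C)O2 | intermediate
9 | potassium 2-hydrazinylidene-2-(5-methoxy-2,2-dimethylchroman-6-yl)acetate (formed in the flask; C=N geometry undefined, either isomer reacts) | NN=C(C(=O)[O-])c1ccc2c(c1OC)CCC(C)(C)O2.[K+] | intermediate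
10 | 2-(5-methoxy-2,2-dimethylchroman-6-yl)acetic acid | OC(=O)Cc1ccc2c(c1OC)CCC(C)(C)O2 | intermediate
11 | 2,4-dihydroxy-6-methoxybenzaldehyde | O=Cc1c(O)cc(O)cc1OC | starting material
12 | 7-acetoxy-5-methoxy-3-(5-methoxy-2,2-dimethylchroman-6-yl)-2H-chromen-2-one (formed in the flask) | CC(=O)Oc1cc(OC)c2cc(-c3ccc4c(c3OC)CCC(C)(C)O4)c(=O)oc2c1 | intermediate
13 | 7-hydroxy-5-methoxy-3-(5-methoxy-2,2-dimethylchroman-6-yl)-2H-chromen-2-one (CNP0139207.0; no stereocentre) | COc1c(-c2cc3c(OC)cc(O)cc3oc2=O)ccc2c1CCC(C)(C)O2 | target

Total step count: 5. Longest linear sequence: 5 steps (1 → 5 → 7 → 8 → 10 → 13).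

Steps most likely to fail

Step 1. Ring deprotonation next to fluorine with loss of fluoride to an aryne, base-induced isomerisation of the epoxide to an allylic alkoxide, or stalling of the fluoride displacement may erode the one-flask annulation. The fallback sets out from 1 and 2 and comes back at 5, making the two bonds in separate operations. Radical bromination of 1 (NBS, dibenzoyl peroxide cat., PhCF3, 85 °C) should give 2,6-difluorobenzyl bromide F1. Magnesium in Et2O should convert it into 2,6-difluorobenzylmagnesium bromide F2, which with 2 and CuI (cat.) at −20 °C should give 4-(2,6-difluorophenyl)-2-methylbutan-2-ol F3 after aqueous work-up. KOtBu in DMF at 80 °C should then close the ring by intramolecular SNAr to 5.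

Step 2. Acylation ortho instead of para to O1, or Lewis-acid ionisation of the tertiary C2–O1 bond, may lower the yield. The fallback sets out from 5 and comes back at 7. Fluorine-directed ortho-lithiation (n-BuLi, PMDTA, THF, −78 °C) should give (5-fluoro-2,2-dimethylchroman-6-yl)lithium F4. Adding it to an excess of dimethyl oxalate (COC(=O)C(=O)OC) at −78 °C should give 7.

Step 4. Hydrazide formation at the ester, incomplete decomposition of the hindered hydrazone, or nucleophilic loss of the C5 methyl ether at 190 °C may occur. The fallback sets out from 8 and comes back at 10. Acid-promoted catalytic hydrogenolysis (H2, Pd/C, AcOH, H2SO4 cat., 50 °C) should reduce the benzylic ketone through methyl 2-hydroxy-2-(5-methoxy-2,2-dimethylchroman-6-yl)acetate F5 (racemic, not isolated) to methyl 2-(5-methoxy-2,2-dimethylchroman-6-yl)acetate F6. Saponification (LiOH, THF/H2O; aq. HCl) should then give 10.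

Further compounds
F1 | step 1 | 2,6-difluorobenzyl bromide | BrCc1c(F)cccc1F
F2 | step 1 | 2,6-difluorobenzylmagnesium bromide | Br[Mg]Cc1c(F)cccc1F
F3 | step 1 | 4-(2,6-difluorophenyl)-2-methylbutan-2-ol | CC(C)(O)CCc1c(F)cccc1F
F4 | step 2 | (5-fluoro-2,2-dimethylchroman-6-yl)lithium | [Li]c1ccc2c(c1F)CCC(C)(C)O2
F5 | step 4 | methyl 2-hydroxy-2-(5-methoxy-2,2-dimethylchroman-6-yl)acetate (racemic) | COC(=O)C(O)c1ccc2c(c1OC)CCC(C)(C)O2
F6 | step 4 | methyl 2-(5-methoxy-2,2-dimethylchroman-6-yl)acetate | COC(=O)Cc1ccc2c(c1OC)CCC(C)(C)O2
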